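**Retrosynthetic overview**
1. The target comes from its tris-silyl ether by buffered fluoride at the very end, which spares the polyene and the α-hydroxy ketone.
2. The aryl–C1 bond comes from the Weinreb amide of the (R)-2-silyloxy acid and 2,4-bis(triisopropylsilyloxy)phenyllithium (from 4-bromoresorcinol).
3. The C2 configuration comes from lipase kinetic resolution of the racemic 2-hydroxy ester; the unreacted ester is (R).
4. The key C2–C3 bond comes from α-selective carbonyl allylation of ethyl glyoxylate with (2E,6E)-farnesylbarium chloride, made from (2E,6E)-farnesol through the chloride. This forms the homoallylic alcohol of the target directly.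
5. No ring is formed in the route; the benzene ring is bought as 4-bromoresorcinol.

Assumption: isomerically pure (2E,6E)-farnesol is bought, and ethyl glyoxylate (sold as a polymeric toluene solution) is cracked to the monomer by distillation from P2O5 just before use.

**Route**

Step 1
Reactants: 1 (2E,6E)-farnesol
Product: 3 (2E,6E)-farnesyl chloride, via farnesyl mesylate 2 (not isolated)
Conditions: MsCl, 2,4,6-collidine, LiCl, DMF, 0 °C
Reagents that add atoms: lithium chloride, [Li+].[Cl-]
Why: Mesylation and in-flask SN2 displacement by chloride (Collington–Meyers allylic chlorination) turn the primary allylic alcohol into the chloride at 0 °C without allylic transposition or loss of E geometry, and no stereocenter is involved.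

Step 2
Reactants: 3 (2E,6E)-farnesyl chloride; 4 ethyl glyoxylate
Product: 6 rac-ethyl (4E,8E)-2-hydroxy-5,9,13-trimethyltetradeca-4,8,12-trienoate, via farnesylbarium chloride 5 (not isolated)
Conditions: activated barium (BaI2, Li, biphenyl, THF, rt); 3, THF, −78 °C; then cannulated into 4 (1.5 equiv), −78 °C; aq. NH4Cl
Reagents that add atoms: none
Why: Carbonyl allylation with an allylbarium reagent (Yamamoto conditions): the reagent made from activated zerovalent barium at −78 °C keeps its 2E geometry and attacks the aldehyde, far more electrophilic than the ester, through its unsubstituted α-carbon, so the linear homoallylic alcohol forms with C2 still racemic and the minor branched γ-adduct is removed by chromatography.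

Step 3
Reactants: 6 rac-ethyl (4E,8E)-2-hydroxy-5,9,13-trimethyltetradeca-4,8,12-trienoate
Product: 7 ethyl (2R,4E,8E)-2-hydroxy-5,9,13-trimethyltetradeca-4,8,12-trienoate
Conditions: Burkholderia cepacia lipase (lipase PS), pH 7 phosphate buffer/t-BuOMe, 30 °C, to 55–60% conversion; aq. NaHCO3 wash
Reagents that add atoms: none
Why: Enzymatic kinetic resolution by enantioselective ester hydrolysis: the lipase hydrolyses the (S)-2-hydroxy ester much faster, as it does for other 2-hydroxy alkanoates, so the ester recovered past 50% conversion is the (R)-enantiomer in high ee and C2 is thereby set.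

Step 4
Reactants: 7 ethyl (2R,4E,8E)-2-hydroxy-5,9,13-trimethyltetradeca-4,8,12-trienoate
Product: 8 ethyl (2R,4E,8E)-2-[(tert-butyldimethylsilyl)oxy]-5,9,13-trimethyltetradeca-4,8,12-trienoate
Conditions: TBSCl, imidazole, DMF, rt
Reagents that add atoms: tert-butyldimethylsilyl chloride, CC(C)(C)[Si](C)(C)Cl
Why: Imidazole-promoted O-silylation (Corey protocol) masks the secondary alcohol so that it neither quenches the organometallics of steps 5 and 7 nor lets C2 epimerise.

Step 5
Reactants: 8 ethyl (2R,4E,8E)-2-[(tert-butyldimethylsilyl)oxy]-5,9,13-trimethyltetradeca-4,8,12-trienoate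
Product: 9 (2R,4E,8E)-2-[(tert-butyldimethylsilyl)oxy]-N-methoxy-N,5,9,13-tetramethyltetradeca-4,8,12-trienamide
Conditions: MeNHOMe·HCl, iPrMgCl, THF, −20 → 0 °C
Reagents that add atoms: N,O-dimethylhydroxylamine hydrochloride, CNOC.Cl
Why: Weinreb amide formation by aminolysis of the ester with the chloromagnesium amide of N,O-dimethylhydroxylamine is fast at −20 °C and does not enolise the α-silyloxy ester, so C2 stays (R).

Step 6
Reactants: 10 4-bromoresorcinol
Product: 11 1-bromo-2,4-bis[(triisopropylsilyl)oxy]benzene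
Conditions: TIPSCl, imidazole, DMF, rt → 40 °C
Reagents that add atoms: chlorotriisopropylsilane, CC(C)[Si](Cl)(C(C)C)C(C)C
Why: Imidazole-promoted O-silylation of both phenols; triisopropylsilyl is chosen because it is slow to undergo anionic 1,3-oxygen-to-carbon silyl migration in the ortho-lithiated ring and is removed by fluoride at the end.

Step 7
Reactants: 9 (2R,4E,8E)-2-[(tert-butyldimethylsilyl)oxy]-N-methoxy-N,5,9,13-tetramethyltetradeca-4,8,12-trienamide; 11 1-bromo-2,4-bis[(triisopropylsilyl)oxy]benzene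
Product: 14 (2R,4E,8E)-1-{2,4-bis[(triisopropylsilyl)oxy]phenyl}-2-[(tert-butyldimethylsilyl)oxy]-5,9,13-trimethyltetradeca-4,8,12-trien-1-one, via 2,4-bis(triisopropylsilyloxy)phenyllithium 12 (not isolated), via lithium tetrahedral adduct 13 (not isolated)
Conditions: 11 (1.6 equiv), t-BuLi (3.2 equiv), Et2O, −78 °C; then 9, −78 → −30 °C; aq. NH4Cl
Reagents that add atoms: none
Why: Bromine–lithium exchange followed by Weinreb ketone synthesis: the aryllithium adds once to the amide and the chelated tetrahedral adduct persists until the quench, so there is no over-addition and the C2 stereocenter is carried through unchanged.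

Step 8
Reactants: 14 (2R,4E,8E)-1-{2,4-bis[(triisopropylsilyl)oxy]phenyl}-2-[(tert-butyldimethylsilyl)oxy]-5,9,13-trimethyltetradeca-4,8,12-trien-1-one
Product: 15 (2R,4E,8E)-1-(2,4-dihydroxyphenyl)-2-hydroxy-5,9,13-trimethyltetradeca-4,8,12-trien-1-one
Conditions: Bu4NF, AcOH (1:1), THF, 0 °C → rt
Reagents that add atoms: none
Why: Fluoride desilylation buffered with acetic acid cleaves the two aryl silyl ethers and the α-keto silyl ether under nearly neutral conditions, which avoids base-induced enolisation of the α-hydroxy ketone (loss of C2) and acid-induced cyclisation of the polyene.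

**Compound list**

1 | (2E,6E)-farnesol, (2E,6E)-3,7,11-trimethyldodeca-2,6,10-trien-1-ol | CC(C)=CCC/C(C)=C/CC/C(C)=C/CO | starting material
2 | (2E,6E)-farnesyl methanesulfonate (farnesyl mesylate) | CC(C)=CCC/C(C)=C/CC/C(C)=C/COS(C)(=O)=O | intermediate
3 | (2E,6E)-farnesyl chloride, (2E,6E)-1-chloro-3,7,11-trimethyldodeca-2,6,10-triene | CC(C)=CCC/C(C)=C/CC/C(C)=C/CCl | intermediate
4 | ethyl glyoxylate (ethyl 2-oxoacetate) | CCOC(=O)C=O | starting material
5 | (2E,6E)-farnesylbarium chloride | CC(C)=CCC/C(C)=C/CC/C(C)=C/C[Ba]Cl | intermediate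
6 | rac-ethyl (4E,8E)-2-hydroxy-5,9,13-trimethyltetradeca-4,8,12-trienoate | CC(C)=CCC/C(C)=C/CC/C(C)=C/CC(O)C(=O)OCC | intermediate
7 | ethyl (2R,4E,8E)-2-hydroxy-5,9,13-trimethyltetradeca-4,8,12-trienoate | CC(C)=CCC/C(C)=C/CC/C(C)=C/C[C@@H](O)C(=O)OCC | intermediate
8 | ethyl (2R,4E,8E)-2-[(tert-butyldimethylsilyl)oxy]-5,9,13-trimethyltetradeca-4,8,12-trienoate | CC(C)=CCC/C(C)=C/CC/C(C)=C/C[C@@H](O[Si](C)(C)C(C)(C)C)C(=O)OCC | intermediate
9 | (2R,4E,8E)-2-[(tert-butyldimethylsilyl)oxy]-N-methoxy-N,5,9,13-tetramethyltetradeca-4,8,12-trienamide | CC(C)=CCC/C(C)=C/CC/C(C)=C/C[C@@H](O[Si](C)(C)C(C)(C)C)C(=O)N(C)OC | intermediate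
10 | 4-bromoresorcinol (4-bromobenzene-1,3-diol) | Oc1ccc(Br)c(O)c1 | starting material
11 | 1-bromo-2,4-bis[(triisopropylsilyl)oxy]benzene | CC(C)[Si](Oc1ccc(Br)c(O[Si](C(C)C)(C(C)C)C(C)C)c1)(C(C)C)C(C)C | intermediate
12 | {2,4-bis[(triisopropylsilyl)oxy]phenyl}lithium | CC(C)[Si](Oc1ccc([Li])c(O[Si](C(C)C)(C(C)C)C(C)C)c1)(C(C)C)C(C)C | intermediate
13 | lithium (2R,4E,8E)-1-{2,4-bis[(triisopropylsilyl)oxy]phenyl}-2-[(tert-butyldimethylsilyl)oxy]-1-[methoxy(methyl)amino]-5,9,13-trimethyltetradeca-4,8,12-trien-1-olate (tetrahedral adduct, C1 unassigned) | CC(C)=CCC/C(C)=C/CC/C(C)=C/C[C@@H](O[Si](C)(C)C(C)(C)C)C(O[Li])(N(C)OC)c1ccc(O[Si](C(C)C)(C(C)C)C(C)C)cc1O[Si](C(C)C)(C(C)C)C(C)C | intermediate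
14 | (2R,4E,8E)-1-{2,4-bis[(triisopropylsilyl)oxy]phenyl}-2-[(tert-butyldimethylsilyl)oxy]-5,9,13-trimethyltetradeca-4,8,12-trien-1-one | CC(C)=CCC/C(C)=C/CC/C(C)=C/C[C@@H](O[Si](C)(C)C(C)(C)C)C(=O)c1ccc(O[Si](C(C)C)(C(C)C)C(C)C)cc1O[Si](C(C)C)(C(C)C)C(C)C | intermediate
15 | (2R,4E,8E)-1-(2,4-dihydroxyphenyl)-2-hydroxy-5,9,13-trimethyltetradeca-4,8,12-trien-1-one | CC(C)=CCC/C(C)=C/CC/C(C)=C/C[C@@H](O)C(=O)c1ccc(O)cc1O | target

**Step count and risks**

Total steps: 8. Longest linear sequence: 7 steps (steps 1, 2, 3, 4, 5, 7 and 8, from farnesol 1 to target 15); step 6 is the one-step side branch.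

Most likely to fail, with one fallback each:

- Risk 1, the allylbarium addition of step 2. The activated barium may be poorly formed, the α:γ ratio on the very reactive glyoxylate may be lower than with ordinary aldehydes, or the reagent may add to the ester as well. The fallback makes the same C2–C3 bond with reversed polarity and sets out from farnesol 1. PBr3 (Et2O, 0 °C) gives (2E,6E)-farnesyl bromide F1. F1 alkylates the sodium enolate (NaN(SiMe3)2, THF, −78 → −45 °C) of (S)-4-benzyl-3-{[(4-methoxybenzyl)oxy]acetyl}oxazolidin-2-one F2, which is prepared by N-acylation of (S)-4-benzyloxazolidin-2-one with (4-methoxybenzyloxy)acetyl chloride. Attack anti to the benzyl group of the chelated Z-enolate gives (S)-4-benzyl-3-[(2R,4E,8E)-2-[(4-methoxybenzyl)oxy]-5,9,13-trimethyltetradeca-4,8,12-trienoyl]oxazolidin-2-one F3 with C2 already (R). EtOMgBr in EtOH (0 °C) releases ethyl (2R,4E,8E)-2-[(4-methoxybenzyl)oxy]-5,9,13-trimethyltetradeca-4,8,12-trienoate F4, and DDQ (CH2Cl2/pH 7 buffer) removes the 4-methoxybenzyl group. The fallback comes back to the route at 7, so step 3 is then not needed.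

- Risk 2, the lipase resolution of step 3. The selectivity factor on this long, branched-chain substrate is extrapolated from simpler 2-hydroxy esters and may be too low, and the yield cannot exceed 50%. The fallback sets out from racemic 6 and replaces resolution by oxidation and asymmetric reduction. Dess–Martin periodinane (NaHCO3, CH2Cl2, 0 °C) gives ethyl (4E,8E)-5,9,13-trimethyl-2-oxotetradeca-4,8,12-trienoate F5, which is used at once to avoid migration of the 4,5-alkene into conjugation. Noyori hydrogenation with RuCl2[(R)-BINAP] (H2 50 atm, EtOH, rt) reduces only the ketone, from the face that gives the (R)-2-hydroxy ester, and leaves the isolated trisubstituted alkenes alone. The fallback comes back to the route at 7.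

- Risk 3, the aryllithium addition of step 7. The ortho-silyloxy aryllithium 12 is hindered and may add slowly to amide 9; if the mixture has to be warmed, silyl migration from oxygen to carbon can consume 12. The fallback sets out from 9 and passes through the aldehyde oxidation level. i-Bu2AlH (THF, −78 °C) reduces 9 to (2R,4E,8E)-2-[(tert-butyldimethylsilyl)oxy]-5,9,13-trimethyltetradeca-4,8,12-trienal F6. Aryllithium 12, made from 11 as before, adds to F6 within minutes at −78 °C to give (2R,4E,8E)-1-{2,4-bis[(triisopropylsilyl)oxy]phenyl}-2-[(tert-butyldimethylsilyl)oxy]-5,9,13-trimethyltetradeca-4,8,12-trien-1-ol F7 as both C1 epimers. Dess–Martin periodinane (NaHCO3, CH2Cl2, 0 °C) oxidises F7, and the fallback comes back to the route at 14.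

**Further compounds**

F1 | step 2 | (2E,6E)-farnesyl bromide | CC(C)=CCC/C(C)=C/CC/C(C)=C/CBr
F2 | step 2 | (S)-4-benzyl-3-{[(4-methoxybenzyl)oxy]acetyl}oxazolidin-2-one | COc1ccc(COCC(=O)N2[C@@H](Cc3ccccc3)COC2=O)cc1
F3 | step 2 | (S)-4-benzyl-3-[(2R,4E,8E)-2-[(4-methoxybenzyl)oxy]-5,9,13-trimethyltetradeca-4,8,12-trienoyl]oxazolidin-2-one | CC(C)=CCC/C(C)=C/CC/C(C)=C/C[C@@H](OCc1ccc(OC)cc1)C(=O)N1[C@@H](Cc2ccccc2)COC1=O
F4 | step 2 | ethyl (2R,4E,8E)-2-[(4-methoxybenzyl)oxy]-5,9,13-trimethyltetradeca-4,8,12-trienoate | CC(C)=CCC/C(C)=C/CC/C(C)=C/C[C@@H](OCc1ccc(OC)cc1)C(=O)OCC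
F5 | step 3 | ethyl (4E,8E)-5,9,13-trimethyl-2-oxotetradeca-4,8,12-trienoate | CC(C)=CCC/C(C)=C/CC/C(C)=C/CC(=O)C(=O)OCC
F6 | step 7 | (2R,4E,8E)-2-[(tert-butyldimethylsilyl)oxy]-5,9,13-trimethyltetradeca-4,8,12-trienal | CC(C)=CCC/C(C)=C/CC/C(C)=C/C[C@@H](O[Si](C)(C)C(C)(C)C)C=O
F7 | step 7 | (2R,4E,8E)-1-{2,4-bis[(triisopropylsilyl)oxy]phenyl}-2-[(tert-butyldimethylsilyl)oxy]-5,9,13-trimethyltetradeca-4,8,12-trien-1-ol (C1 epimers) | CC(C)=CCC/C(C)=C/CC/C(C)=C/C[C@@H](O[Si](C)(C)C(C)(C)C)C(O)c1ccc(O[Si](C(C)C)(C(C)C)C(C)C)cc1O[Si](C(C)C)(C(C)C)C(C)C
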